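The bicyclic core is labelled C1 (quaternary, methyl-bearing), C2, C3, C4 (isopropyl-bearing CH), C5 (ring-fusion carbinol), C6, C7, C8 (methyl-bearing alkene carbon), C9 (alkene CH) and C10 (ester-bearing CH). The route rests on cutting the cyclopentane bond C1–C2. In the seven-membered ring C1 is the α′-carbon of the C8=C9–C10=O enone, so its cross-conjugated silyl dienol ether can attack a gold-activated terminal alkyne held on C5 through C4. One 5-endo-dig closure should create C1–C2, the five-membered ring and the quaternary C1 cis to the C5 oxygen. The precursor is a 2-silyloxy-1,4-dimethylcyclohepta-1,3-diene whose C7 (core C5) carries a silyl ether and an (S)-1-isopropylprop-2-ynyl group.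

Key step: step 10

Remark 1: the target as drawn is the cis-fused hydroazulene with the C1 methyl, C5 hydroxyl, C4 isopropyl group and C10 ester oxygen all on the same face; 16 and 17 carry exactly these C1/C4/C5 configurations, so no structure needed correcting.
Remark 2 (assumption): chirality transfer in step 5 is taken to follow the usual course for propargylic mesylates (anti oxidative addition to Pd(0), Pd-to-Zn exchange with retention, suprafacial SE2′ addition), i.e. net inversion at the propargylic carbon; this makes the (R)-mesylate the required enantiomer.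
Remark 3: compounds 10, 11, 12 and 15 are carried as mixtures of C1 epimers (13 and 14 also at C8/C9), which step 9 merges. The dienol ether is made by soft enolisation because an amide base would first metalate the acetylenic C–H. The C5 oxygen stays silylated because a free homopropargylic alcohol would itself add to the gold-bound alkyne.

Step 1
Reactants: 1 rac-4-methylpent-1-yn-3-ol
Product: 2 (3R)-4-methylpent-1-yn-3-ol
Conditions: Novozym 435 (CAL-B), vinyl acetate (3 equiv), pentane, 25 °C, stopped at ca. 55–60 % conversion; alcohol separated from the acetate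
Reagents that add atoms: none
Why: Lipase-catalysed kinetic resolution (transesterification); by the Kazlauskas rule the slim ethynyl group takes the small pocket, the (S)-alcohol should be acetylated faster, and running past half conversion should leave the (R)-alcohol in high ee.

Step 2
Reactants: 2 (3R)-4-methylpent-1-yn-3-ol
Product: 3 (3R)-4-methylpent-1-yn-3-yl methanesulfonate
Conditions: MsCl, Et3N, CH2Cl2, −78 → 0 °C
Reagents that add atoms: methanesulfonyl chloride, CS(=O)(=O)Cl
Why: Standard O-sulfonylation of a secondary propargylic alcohol; the C–O bond is not touched, so the (R) configuration is retained.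

Step 3
Reactants: 4 cycloheptane-1,3-dione; 5 iodomethane
Product: 6 2-methylcycloheptane-1,3-dione
Conditions: MeI, K2CO3, acetone, 56 °C
Reagents that add atoms: iodomethane (5), CI
Why: C-Alkylation of the soft 1,3-dione enolate with methyl iodide under mild carbonate conditions, the usual entry to 2-alkyl-1,3-diones; no stereocentre is formed.

Step 4
Reactants: 6 2-methylcycloheptane-1,3-dione
Product: 7 2-methyl-3-(2-methylpropoxy)cyclohept-2-en-1-one
Conditions: i-BuOH, p-TsOH·H2O (cat.), toluene, reflux, Dean–Stark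
Reagents that add atoms: 2-methylpropan-1-ol, CC(C)CO
Why: Acid-catalysed enol etherification with azeotropic removal of water turns the symmetric dione into its vinylogous ester, leaving one ketone (the future C5) as the only electrophilic carbonyl and C1 planar.

Step 5
Reactants: 7 2-methyl-3-(2-methylpropoxy)cyclohept-2-en-1-one; 3 (3R)-4-methylpent-1-yn-3-yl methanesulfonate
Product: 10 (3S)-3-hydroxy-2-methyl-3-[(3S)-4-methylpent-1-yn-3-yl]cycloheptan-1-one (C2 epimers), via allenylzinc 8 (not isolated), via enol ether carbinol 9 (not isolated)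
Conditions: Pd(OAc)2 (5 mol %), PPh3 (5 mol %), Et2Zn (3 equiv), THF, −78 → −20 → 0 °C; then 1 M HCl, THF, 0 °C
Reagents that add atoms: water, O
Why: Marshall–Tamaru propargylation: Pd(0) opens the mesylate anti, ethyl transfer from zinc gives allenylzinc 8, and its SE2′ addition through a six-membered transition state (zinc on the carbonyl lone pair beside C6H2, away from the C1 methyl) should set C4 by chirality transfer and C5 anti to it, after which dilute acid hydrolyses the enol ether to the seven-ring β-hydroxy ketone, which is slow to dehydrate.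

Step 6
Reactants: 10 (3S)-3-hydroxy-2-methyl-3-[(3S)-4-methylpent-1-yn-3-yl]cycloheptan-1-one
Product: 11 triethyl({(6S)-7-methyl-6-[(3S)-4-methylpent-1-yn-3-yl]-6-[(triethylsilyl)oxy]cyclohept-1-en-1-yl}oxy)silane (C7 epimers)
Conditions: TESOTf (2.5 equiv), Et3N (4 equiv), CH2Cl2, −78 → 0 °C
Reagents that add atoms: triethylsilyl trifluoromethanesulfonate, CC[Si](CC)(CC)OS(=O)(=O)C(F)(F)F
Why: Silyl triflate/amine silylation caps the tertiary alcohol and, by soft enolisation toward the unhindered C9 methylene and not the crowded C1–H, forms the silyl enol ether without a strong base that would metalate the alkyne.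

Step 7
Reactants: 11 triethyl({(6S)-7-methyl-6-[(3S)-4-methylpent-1-yn-3-yl]-6-[(triethylsilyl)oxy]cyclohept-1-en-1-yl}oxy)silane
Product: 12 (6S)-7-methyl-6-[(3S)-4-methylpent-1-yn-3-yl]-6-[(triethylsilyl)oxy]cyclohept-2-en-1-one (C7 epimers)
Conditions: IBX·4-methoxypyridine N-oxide (1.5 equiv), DMSO, 25 °C
Reagents that add atoms: none
Why: Dehydrogenation of a silyl enol ether with the IBX·N-oxide complex (a palladium-free Saegusa-type oxidation) should give the C8=C9 enone at room temperature and leave the terminal alkyne and the tertiary silyl ether alone.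

Step 8
Reactants: 12 (6S)-7-methyl-6-[(3S)-4-methylpent-1-yn-3-yl]-6-[(triethylsilyl)oxy]cyclohept-2-en-1-one
Product: 15 (6S)-3,7-dimethyl-6-[(3S)-4-methylpent-1-yn-3-yl]-6-[(triethylsilyl)oxy]cyclohept-2-en-1-one (C7 epimers), via lithium enolate 13 (not isolated), via sulfilimine 14 (not isolated)
Conditions: Me2CuLi (from MeLi, CuI; 1.3 equiv), Et2O–THF, −78 °C; then t-BuN=S(Cl)Ph (2.5 equiv), −78 → 0 °C
Reagents that add atoms: lithium dimethylcuprate, [Li+].C[Cu-]C
Why: Gilman conjugate addition places the methyl on C8 and the regiodefined lithium enolate is dehydrogenated in the same flask (Mukaiyama dehydrogenation: C9 sulfilimine, then syn-elimination with the C8 hydrogen), which restores the C8=C9 enone and erases the transient C8 and C9 stereocentres.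

Step 9
Reactants: 15 (6S)-3,7-dimethyl-6-[(3S)-4-methylpent-1-yn-3-yl]-6-[(triethylsilyl)oxy]cyclohept-2-en-1-one
Product: 16 tert-butyl({(7S)-1,4-dimethyl-7-[(3S)-4-methylpent-1-yn-3-yl]-7-[(triethylsilyl)oxy]cyclohepta-1,3-dien-2-yl}oxy)dimethylsilane
Conditions: TBSOTf (1.5 equiv), Et3N (3 equiv), CH2Cl2, −78 → 0 °C
Reagents that add atoms: tert-butyldimethylsilyl trifluoromethanesulfonate, CC(C)(C)[Si](C)(C)OS(=O)(=O)C(F)(F)F
Why: Soft enolisation of an enone with a silyl triflate and triethylamine is kinetically α′-selective, so deprotonation of the O-silylated enone at C1 should give the cross-conjugated 2-silyloxydiene and merge both C1 epimers into one compound, again without metalating the alkyne.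

Step 10
Reactants: 16 tert-butyl({(7S)-1,4-dimethyl-7-[(3S)-4-methylpent-1-yn-3-yl]-7-[(triethylsilyl)oxy]cyclohepta-1,3-dien-2-yl}oxy)dimethylsilane
Product: 17 (3S,3aS,8aS)-6,8a-dimethyl-3-(propan-2-yl)-3a-[(triethylsilyl)oxy]-3a,4,5,8a-tetrahydroazulen-8(3H)-one
Conditions: Ph3PAuCl (10 mol %), AgBF4 (10 mol %), CH2Cl2–MeOH (10:1), 23 → 40 °C
Reagents that add atoms: none
Why: Cationic gold(I) binds the terminal alkyne and C1, the only nucleophilic carbon of the 2-silyloxydiene, adds anti to the metal at the terminal carbon C2, giving a vinylgold at C3 and a silyloxocarbenium ion at C10; methanol then takes the silyl group (restoring the C10 enone) and protodeaurates C3. The closest known reaction type is the gold(I)-catalysed 5-endo-dig carbocyclisation of silyl enol ethers onto alkynes (Conia-ene type). The cyclopentene ring C1–C2–C3–C4–C5 closes in the 5-endo-dig mode, the 4-exo alternative at C3 being too strained. The new quaternary stereocentre C1 is controlled by the existing C5 centre: the two-atom tether can only reach the face of C1 syn to the C5–C4 bond, so the ring fusion must be cis and the C1 methyl ends up cis to the C5 oxygen. The step needs C- over O-cyclisation and ring closure before loss of the dienol silyl group; the hindered tertiary triethylsilyl ether is a poor nucleophile, no base is present so the β-silyloxy ketone cannot eliminate, and the tetrasubstituted dienol ether is the most electron-rich π-system within reach of the alkyne.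

Step 11
Reactants: 17 (3S,3aS,8aS)-6,8a-dimethyl-3-(propan-2-yl)-3a-[(triethylsilyl)oxy]-3a,4,5,8a-tetrahydroazulen-8(3H)-one
Product: 18 (3R,3aS,8aS)-6,8a-dimethyl-3-(propan-2-yl)-3a-[(triethylsilyl)oxy]-1,2,3,3a,4,5-hexahydroazulen-8(8aH)-one
Conditions: H2 (10 atm), RhCl(PPh3)3 (10 mol %), benzene–EtOH, 40 °C
Reagents that add atoms: none
Why: Homogeneous hydrogenation with Wilkinson's catalyst should reduce the cis-disubstituted cyclopentene much faster than the trisubstituted, conjugated C8=C9 bond and does not touch the ketone; no stereocentre is formed.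

Step 12
Reactants: 18 (3R,3aS,8aS)-6,8a-dimethyl-3-(propan-2-yl)-3a-[(triethylsilyl)oxy]-1,2,3,3a,4,5-hexahydroazulen-8(8aH)-one
Product: 19 (3R,3aS,8aS)-3a-hydroxy-6,8a-dimethyl-3-(propan-2-yl)-1,2,3,3a,4,5-hexahydroazulen-8(8aH)-one
Conditions: HF·pyridine, THF–pyridine, 0 → 23 °C
Reagents that add atoms: none
Why: Fluoride cleavage of the silyl ether under buffered, non-basic conditions frees the tertiary alcohol without retro-aldol opening of the β-hydroxy ketone, and dehydration toward C1 is impossible because C1 is quaternary.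

Step 13
Reactants: 19 (3R,3aS,8aS)-3a-hydroxy-6,8a-dimethyl-3-(propan-2-yl)-1,2,3,3a,4,5-hexahydroazulen-8(8aH)-one
Product: 21 (3R,3aS,8S,8aR)-6,8a-dimethyl-3-(propan-2-yl)-1,2,3,3a,4,5,8,8a-octahydroazulene-3a,8-diol, via borinate chelate 20 (not isolated)
Conditions: Et2BOMe (1.2 equiv), THF–MeOH (4:1), 23 → −78 °C; NaBH4, −78 °C; MeOH co-evaporation
Reagents that add atoms: none
Why: Narasaka–Prasad reduction: the C5 borinate chelates the C10 carbonyl on the ring face that carries the C5 oxygen, borohydride attacks C10 from the opposite face in a 1,2-sense, and the new C10 hydroxyl should therefore end up cis (syn) to the C5 hydroxyl and the C1 methyl.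

Step 14
Reactants: 21 (3R,3aS,8S,8aR)-6,8a-dimethyl-3-(propan-2-yl)-1,2,3,3a,4,5,8,8a-octahydroazulene-3a,8-diol; 22 4-methoxybenzoyl chloride
Product: 23 (3R,3aS,8S,8aR)-3a-hydroxy-6,8a-dimethyl-3-(propan-2-yl)-1,2,3,3a,4,5,8,8a-octahydroazulen-8-yl 4-methoxybenzoate
Conditions: 4-MeOC6H4COCl (1.5 equiv), pyridine, DMAP (cat.), CH2Cl2, 0 → 23 °C
Reagents that add atoms: 4-methoxybenzoyl chloride (22), COc1ccc(C(Cl)=O)cc1
Why: DMAP-catalysed acylation with an acid chloride should esterify the secondary allylic alcohol, whereas the tertiary ring-fusion alcohol is too hindered to react, so the target is reached without a protecting group.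

Compound list
1 | rac-4-methylpent-1-yn-3-ol | CC(C)C(O)C#C | starting material
2 | (3R)-4-methylpent-1-yn-3-ol | C#C[C@@H](C(C)C)O | intermediate
3 | (3R)-4-methylpent-1-yn-3-yl methanesulfonate | C#C[C@@H](C(C)C)OS(C)(=O)=O | intermediate
4 | cycloheptane-1,3-dione | O=C1CCCCC(=O)C1 | starting material
5 | iodomethane | CI | starting material
6 | 2-methylcycloheptane-1,3-dione | CC1C(=O)CCCCC1=O | intermediate
7 | 2-methyl-3-(2-methylpropoxy)cyclohept-2-en-1-one | CC(C)COC1=C(C)C(=O)CCCC1 | intermediate
8 | (aS)-ethyl(4-methylpenta-1,2-dien-1-yl)zinc | [H]C([Zn]CC)=[C@]=C([H])C(C)C | intermediate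
9 | (1S)-2-methyl-3-(2-methylpropoxy)-1-[(3S)-4-methylpent-1-yn-3-yl]cyclohept-2-en-1-ol | C#C[C@H](C(C)C)[C@@]1(O)CCCCC(OCC(C)C)=C1C | intermediate
10 | (3S)-3-hydroxy-2-methyl-3-[(3S)-4-methylpent-1-yn-3-yl]cycloheptan-1-one, C2 epimers | C#C[C@H](C(C)C)[C@@]1(O)CCCCC(=O)C1C | intermediate
11 | triethyl({(6S)-7-methyl-6-[(3S)-4-methylpent-1-yn-3-yl]-6-[(triethylsilyl)oxy]cyclohept-1-en-1-yl}oxy)silane, C7 epimers | C#C[C@H](C(C)C)[C@@]1(O[Si](CC)(CC)CC)CCCC=C(O[Si](CC)(CC)CC)C1C | intermediate
12 | (6S)-7-methyl-6-[(3S)-4-methylpent-1-yn-3-yl]-6-[(triethylsilyl)oxy]cyclohept-2-en-1-one, C7 epimers | C#C[C@H](C(C)C)[C@@]1(O[Si](CC)(CC)CC)CCC=CC(=O)C1C | intermediate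
13 | lithium (6S)-3,7-dimethyl-6-[(3S)-4-methylpent-1-yn-3-yl]-6-[(triethylsilyl)oxy]cyclohept-1-en-1-olate, C3/C7 epimers | C#C[C@H](C(C)C)[C@@]1(O[Si](CC)(CC)CC)CCC(C)C=C(O[Li])C1C | intermediate
14 | (6S)-2-(N-tert-butyl-S-phenylsulfinimidoyl)-3,7-dimethyl-6-[(3S)-4-methylpent-1-yn-3-yl]-6-[(triethylsilyl)oxy]cycloheptan-1-one, diastereomer mixture | C#C[C@H](C(C)C)[C@@]1(O[Si](CC)(CC)CC)CCC(C)C(S(=NC(C)(C)C)c2ccccc2)C(=O)C1C | intermediate
15 | (6S)-3,7-dimethyl-6-[(3S)-4-methylpent-1-yn-3-yl]-6-[(triethylsilyl)oxy]cyclohept-2-en-1-one, C7 epimers | C#C[C@H](C(C)C)[C@@]1(O[Si](CC)(CC)CC)CCC(C)=CC(=O)C1C | intermediate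
16 | tert-butyl({(7S)-1,4-dimethyl-7-[(3S)-4-methylpent-1-yn-3-yl]-7-[(triethylsilyl)oxy]cyclohepta-1,3-dien-2-yl}oxy)dimethylsilane | C#C[C@H](C(C)C)[C@@]1(O[Si](CC)(CC)CC)CCC(C)=CC(O[Si](C)(C)C(C)(C)C)=C1C | intermediate
17 | (3S,3aS,8aS)-6,8a-dimethyl-3-(propan-2-yl)-3a-[(triethylsilyl)oxy]-3a,4,5,8a-tetrahydroazulen-8(3H)-one, cis-fused | O=C1C=C(C)CC[C@]2(O[Si](CC)(CC)CC)[C@@H](C(C)C)C=C[C@]12C | intermediate
18 | (3R,3aS,8aS)-6,8a-dimethyl-3-(propan-2-yl)-3a-[(triethylsilyl)oxy]-1,2,3,3a,4,5-hexahydroazulen-8(8aH)-one | O=C1C=C(C)CC[C@]2(O[Si](CC)(CC)CC)[C@@H](C(C)C)CC[C@]12C | intermediate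
19 | (3R,3aS,8aS)-3a-hydroxy-6,8a-dimethyl-3-(propan-2-yl)-1,2,3,3a,4,5-hexahydroazulen-8(8aH)-one | O=C1C=C(C)CC[C@]2(O)[C@@H](C(C)C)CC[C@]12C | intermediate
20 | O-diethylboryl derivative (borinate chelate) of 19 | O=C1C=C(C)CC[C@]2(OB(CC)CC)[C@@H](C(C)C)CC[C@]12C | intermediate
21 | (3R,3aS,8S,8aR)-6,8a-dimethyl-3-(propan-2-yl)-1,2,3,3a,4,5,8,8a-octahydroazulene-3a,8-diol | O[C@H]1C=C(C)CC[C@]2(O)[C@@H](C(C)C)CC[C@]12C | intermediate
22 | 4-methoxybenzoyl chloride | COc1ccc(C(Cl)=O)cc1 | starting material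
23 | (3R,3aS,8S,8aR)-3a-hydroxy-6,8a-dimethyl-3-(propan-2-yl)-1,2,3,3a,4,5,8,8a-octahydroazulen-8-yl 4-methoxybenzoate (CNP0158828.1) | COc1ccc(C(=O)O[C@H]2C=C(C)CC[C@]3(O)[C@@H](C(C)C)CC[C@]23C)cc1 | target

Total step count: 14. Longest linear sequence: 12 steps (steps 3–14 from cycloheptane-1,3-dione; the branch through steps 1, 2 and 5–14 is equally long).

Steps most likely to fail

Step 10. What may go wrong: the C5 silyl ether oxygen may attack the gold-bound alkyne (dihydrofuran formation with loss of the silyl group), or the methanolic medium may protodesilylate the dienol ether before the C–C bond forms. The fallback sets out from 15 and rejoins the route at 17, making the same C1–C2 bond by palladium-catalysed intramolecular α-alkenylation of the ketone. NIS/AgNO3 in acetone converts 15 into (6S)-6-[(3S)-1-iodo-4-methylpent-1-yn-3-yl]-3,7-dimethyl-6-[(triethylsilyl)oxy]cyclohept-2-en-1-one F1. Diimide (2-nitrobenzenesulfonylhydrazide, Et3N) reduces it to (6S)-6-[(1Z,3S)-1-iodo-4-methylpent-1-en-3-yl]-3,7-dimethyl-6-[(triethylsilyl)oxy]cyclohept-2-en-1-one F2. Pd(PPh3)4/KOPh in THF at 70 °C should then couple C1 with C2 and give 17, because only the C1 enolate can reach the vinylpalladium.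

Step 5. What may go wrong: addition of the allenylzinc to the electron-rich vinylogous-ester carbonyl may be slow, so that the reagent loses its configuration before it reacts and ee and dr erode. The fallback sets out from 1 and 7 and rejoins at 10, trading chirality transfer for a robust racemic addition followed by resolution. PBr3/pyridine converts 1 into 3-bromo-4-methylpent-1-yne F3. Its Barbier reaction with activated zinc and 7 in THF at 25–40 °C (zinc-mediated ketone propargylation through the same closed transition state, with no demand on configurational stability) should give racemic anti 2-methyl-3-(2-methylpropoxy)-1-(4-methylpent-1-yn-3-yl)cyclohept-2-en-1-ol F4. The same acidic work-up gives racemic anti 3-hydroxy-2-methyl-3-(4-methylpent-1-yn-3-yl)cycloheptan-1-one F5, and preparative chromatography of F5 on a chiral stationary phase delivers 10.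

Step 9. What may go wrong: poor regioselectivity of enolisation, the amine removing a γ-proton (C8 methyl or C7) of the O-silylated enone instead of the crowded C1–H, which gives linear dienol ethers that cannot close the five-membered ring. The fallback sets out from 6 and rejoins at 18; it carries the C1=C10 silyl enol ether over from the vinylogous ester and adds the C8 methyl and the C8=C9 bond only after ring closure, when C1 is quaternary.
- TBSCl/imidazole turns 6 into 3-[(tert-butyldimethylsilyl)oxy]-2-methylcyclohept-2-en-1-one F6.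
- Addition of allenylzinc 8 (as in step 5, neutral work-up) gives (1S)-3-[(tert-butyldimethylsilyl)oxy]-2-methyl-1-[(3S)-4-methylpent-1-yn-3-yl]cyclohept-2-en-1-ol F7.
- TESOTf/2,6-lutidine gives tert-butyl({(7S)-1-methyl-7-[(3S)-4-methylpent-1-yn-3-yl]-7-[(triethylsilyl)oxy]cyclohept-1-en-2-yl}oxy)dimethylsilane F8.
- Gold catalysis as in step 10 gives (3S,3aS,8aS)-8a-methyl-3-(propan-2-yl)-3a-[(triethylsilyl)oxy]-3a,4,5,6,7,8a-hexahydroazulen-8(3H)-one F9.
- Wilkinson hydrogenation gives (3R,3aS,8aS)-8a-methyl-3-(propan-2-yl)-3a-[(triethylsilyl)oxy]octahydroazulen-8(1H)-one F10.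
- IBX in DMSO at 70 °C (only C9 can enolise) gives (3R,3aS,8aS)-8a-methyl-3-(propan-2-yl)-3a-[(triethylsilyl)oxy]-1,2,3,3a,4,5-hexahydroazulen-8(8aH)-one F11.
- Me2CuLi followed by the sulfinimidoyl chloride as in step 8, through the lithium enolate F12 and the C9 sulfilimine F13, gives 18.

Further compounds
F1 | step 10 | (6S)-6-[(3S)-1-iodo-4-methylpent-1-yn-3-yl]-3,7-dimethyl-6-[(triethylsilyl)oxy]cyclohept-2-en-1-one | IC#C[C@H](C(C)C)[C@@]1(O[Si](CC)(CC)CC)CCC(C)=CC(=O)C1C
F2 | step 10 | (6S)-6-[(1Z,3S)-1-iodo-4-methylpent-1-en-3-yl]-3,7-dimethyl-6-[(triethylsilyl)oxy]cyclohept-2-en-1-one | I/C=C\[C@H](C(C)C)[C@@]1(O[Si](CC)(CC)CC)CCC(C)=CC(=O)C1C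
F3 | step 5 | 3-bromo-4-methylpent-1-yne (racemic) | CC(C)C(Br)C#C
F4 | step 5 | racemic anti 2-methyl-3-(2-methylpropoxy)-1-(4-methylpent-1-yn-3-yl)cyclohept-2-en-1-ol (relative configuration shown) | C#C[C@H](C(C)C)[C@@]1(O)CCCCC(OCC(C)C)=C1C
F5 | step 5 | racemic anti 3-hydroxy-2-methyl-3-(4-methylpent-1-yn-3-yl)cycloheptan-1-one (relative configuration shown) | C#C[C@H](C(C)C)[C@@]1(O)CCCCC(=O)C1C
F6 | step 9 | 3-[(tert-butyldimethylsilyl)oxy]-2-methylcyclohept-2-en-1-one | CC1=C(O[Si](C)(C)C(C)(C)C)CCCCC1=O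
F7 | step 9 | (1S)-3-[(tert-butyldimethylsilyl)oxy]-2-methyl-1-[(3S)-4-methylpent-1-yn-3-yl]cyclohept-2-en-1-ol | C#C[C@H](C(C)C)[C@@]1(O)CCCCC(O[Si](C)(C)C(C)(C)C)=C1C
F8 | step 9 | tert-butyl({(7S)-1-methyl-7-[(3S)-4-methylpent-1-yn-3-yl]-7-[(triethylsilyl)oxy]cyclohept-1-en-2-yl}oxy)dimethylsilane | C#C[C@H](C(C)C)[C@@]1(O[Si](CC)(CC)CC)CCCCC(O[Si](C)(C)C(C)(C)C)=C1C
F9 | step 9 | (3S,3aS,8aS)-8a-methyl-3-(propan-2-yl)-3a-[(triethylsilyl)oxy]-3a,4,5,6,7,8a-hexahydroazulen-8(3H)-one | O=C1CCCC[C@]2(O[Si](CC)(CC)CC)[C@@H](C(C)C)C=C[C@]12C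
F10 | step 9 | (3R,3aS,8aS)-8a-methyl-3-(propan-2-yl)-3a-[(triethylsilyl)oxy]octahydroazulen-8(1H)-one | O=C1CCCC[C@]2(O[Si](CC)(CC)CC)[C@@H](C(C)C)CC[C@]12C
F11 | step 9 | (3R,3aS,8aS)-8a-methyl-3-(propan-2-yl)-3a-[(triethylsilyl)oxy]-1,2,3,3a,4,5-hexahydroazulen-8(8aH)-one | O=C1C=CCC[C@]2(O[Si](CC)(CC)CC)[C@@H](C(C)C)CC[C@]12C
F12 | step 9 | lithium enolate of the 6-methyl ketone (C8 enolate oxygen, C6 epimers; numbering as in 18) | [Li]OC1=CC(C)CC[C@]2(O[Si](CC)(CC)CC)[C@@H](C(C)C)CC[C@]12C
F13 | step 9 | 7-(N-tert-butyl-S-phenylsulfinimidoyl)-6-methyl ketone (diastereomer mixture; numbering as in 18) | O=C1C(S(=NC(C)(C)C)c3ccccc3)C(C)CC[C@]2(O[Si](CC)(CC)CC)[C@@H](C(C)C)CC[C@]12C
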